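## Retrosynthetic overview

1. Hydrindane numbering: C1 side-chain carbon, C2 ketone, C3a/C7a ring fusion, C4 methylidene carbon, C5/C6 ester carbons, C7 isopropyl carbon. The target comes from the trans-fused enone 16 by cis-dihydroxylation (C5, C6), C4 methylenation, two acylations, C2 oxidation and acetylation.
2. Enone 16 comes from the 2-vinylcyclobutanol 13 by an alkoxide-accelerated [1,3] shift that opens the cyclobutane and creates the six-membered ring. Ring order: cyclopentene (bought), cyclobutanone (step 2), cyclohexene (step 9).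
3. The C2 oxygen and the C1 side chain are installed on the rigid bicyclo[3.2.0]heptenone 7 (bromohydrin, α-bromo ketone, syn aldol), followed by a lipase resolution.
4. Ketone 7 comes from isopropyl(vinyl)ketene and cyclopentadiene by a (2+2) cycloaddition that forms C4–C3a and C7–C7a.
5. Enabling feature: the arc C4–C5–C6–C7 of the six-membered ring is bonded at both ends to the fusion bond C3a–C7a. C4/C7 map onto the C=C of a ketene, C5/C6 onto a vinyl group on it, and C3a–C7a with C3, C2, C1 onto cyclopentadiene.

Key step: step 2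

Remark: α/β denote the faces of the hydrindane with H-7a defined as α. Compounds 7–13 are carried as mixtures of epimers at the quaternary C7 of the bicycle (isopropyl endo drawn); both converge in step 9. Compounds 1, 2, 21 and 24 are taken as purchased, and 4 is cracked from commercial dicyclopentadiene.

## Route

Step 1
Reactants: 1 isopropylmalonic acid; 2 acetaldehyde
Product: 3 (E)-2-isopropylbut-2-enoic acid
Conditions: MeCHO (3 equiv), pyridine, piperidine (cat.), sealed tube, 70 °C
Reagents that add atoms: none
Why: Knoevenagel–Doebner condensation; the β-hydroxy diacid from a monosubstituted malonic acid can only collapse by decarboxylative dehydration, which gives the α-branched enoic acid (the alkene geometry is lost in step 2).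

Step 2
Reactants: 3; 4 cyclopenta-1,3-diene
Product: 7 rac-(1R,5S,7S)-7-isopropyl-7-vinylbicyclo[3.2.0]hept-2-en-6-one, via acid chloride 5 (not isolated), via isopropyl(vinyl)ketene 6 (not isolated)
Conditions: (COCl)2, DMF (cat.), CH2Cl2, 0 °C to rt, evaporate; then Et3N (slow addition), cyclopentadiene (5 equiv), CHCl3, 50 °C
Reagents that add atoms: none
Why: Triethylamine removes HCl across the γ-methyl group and the acyl chloride to give ketene 6, which adds to cyclopentadiene in a thermal [π2s+π2a] ketene–alkene (2+2) cycloaddition, the established reaction type for alkyl(vinyl)ketenes and cyclopentadiene. The cyclobutanone ring is closed by this cycloaddition in one event: the electrophilic ketene carbonyl carbon (future C4) bonds to the diene terminus (future C3a) and the substituted ketene carbon (future C7) to the adjacent internal carbon (future C7a), leaving the future C1=C2 alkene for later use. Both bonds form on one face of the diene, so the fusion is cis; C7a keeps this configuration to the end (racemic here, resolved in step 6), whereas C3a is inverted later by equilibration. The quaternary carbon is set by the usual preference of the larger ketene substituent for the endo position, but it is of no consequence because it becomes sp2 in step 9. The step needs (2+2) over (4+2) periselectivity (secured by the orthogonal ketene π system), the regiochemistry (secured by ketene polarity and allylic stabilisation in the diene) and cycloaddition over ketene dimerisation (secured by slow generation of 6 in excess diene).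

Step 3
Reactants: 7
Product: 8 rac-2-exo-bromo-3-endo-hydroxy-7-endo-isopropyl-7-exo-vinylbicyclo[3.2.0]heptan-6-one
Conditions: N-bromoacetamide, acetone/H2O (4:1), 0 °C to rt
Reagents that add atoms: N-bromoacetamide CC(=O)NBr; water O
Why: Bromohydrin formation; the bromonium ion forms on the convex exo face of the cyclopentene (far more nucleophilic than the vinyl group) and water opens it trans at the carbon remote from the ring fusion, as in the parent bicyclo[3.2.0]hept-2-en-6-one series, because endo attack next to the fusion is blocked by the cyclobutane and its endo isopropyl group.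

Step 4
Reactants: 8
Product: 9 rac-2-exo-bromo-7-endo-isopropyl-7-exo-vinylbicyclo[3.2.0]heptane-3,6-dione
Conditions: Dess–Martin periodinane, NaHCO3, CH2Cl2, rt
Reagents that add atoms: none
Why: Dess–Martin oxidation of the secondary carbinol gives the α-bromo ketone, a regiochemically defined enolate precursor for the future C1.

Step 5
Reactants: 9; 2 acetaldehyde
Product: 10 rac-2-exo-(1-hydroxyethyl)-7-endo-isopropyl-7-exo-vinylbicyclo[3.2.0]heptane-3,6-dione (syn aldol)
Conditions: Sn powder (activated), MeCHO (3 equiv), THF, −10 °C to rt; aq. NH4Cl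
Reagents that add atoms: none
Why: Reformatsky-type aldol through a divalent tin enolate formed by insertion of tin into the C–Br bond; acetaldehyde should add from the convex exo face (side chain trans to the cyclobutane bond at the neighbouring bridgehead), and tin enolates are syn-selective whatever the enolate geometry, which sets the carbinol relative to the ring.

Step 6
Reactants: 10
Product: 11 2-exo-[(1R)-1-acetoxyethyl]-7-endo-isopropyl-7-exo-vinylbicyclo[3.2.0]heptane-3,6-dione (single enantiomer)
Conditions: Candida antarctica lipase B (immobilised), vinyl acetate, MTBE, 30 °C, stopped near half conversion; chromatography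
Reagents that add atoms: vinyl acetate C=COC(C)=O
Why: Lipase-catalysed kinetic resolution by transesterification; the enzyme acylates the (R)-configured methyl carbinol (Kazlauskas rule), which is the enantiomer with the ring configuration of the target, and the unreacted (1′S)-enantiomer is removed.

Step 7
Reactants: 11
Product: 12 2-exo-[(1R)-1-hydroxyethyl]-7-endo-isopropyl-7-exo-vinylbicyclo[3.2.0]heptane-3-endo,6-endo-diol
Conditions: LiAlH4, THF, 0 °C to rt; Fieser work-up
Reagents that add atoms: none
Why: Hydride reduction of both ketones and the acetate; the cyclobutanone should be attacked from the exo face, and the configuration of the new cyclopentanol is of no consequence because this carbon is reoxidised in step 18.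

Step 8
Reactants: 12
Product: 13 3-O,1′-O-(di-tert-butylsilylene) derivative of 12 (6-endo-hydroxyl free)
Conditions: tBu2Si(OTf)2, 2,6-lutidine, CH2Cl2, 0 °C
Reagents that add atoms: di-tert-butylsilyl bis(trifluoromethanesulfonate) CC(C)(C)[Si](OS(=O)(=O)C(F)(F)F)(OS(=O)(=O)C(F)(F)F)C(C)(C)C
Why: Cyclic silylene formation is selective for the 1,3-diol (six-membered dioxasilinane); the hindered cyclobutanol stays free for step 9.

Step 9
Reactants: 13
Product: 14 cis-fused 7-isopropyl-2,3,3a,4,5,7a-hexahydro-1H-inden-4-ol carrying the 2β-O,1′-O-silylene and the 1α-[(1R)-1-oxyethyl] chain (H-3a α; H-7a α; C6=C7; C4 epimers)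
Conditions: KH, 18-crown-6 (cat.), THF, 0 to 25 °C; then H2O
Reagents that add atoms: none
Why: Alkoxide-accelerated [1,3] shift of a 2-vinylcyclobutanol (Danheiser ring expansion); the potassium alkoxide weakens the bond to the vinyl-bearing carbon, the allyl anion recloses through its terminus onto the aldehyde carbon, and release of cyclobutane strain drives the formation of the cyclohexenol; the new carbinol centre is removed in step 10.

Step 10
Reactants: 14
Product: 16 trans-fused 7α-isopropyl-1,2,3,3a,7,7a-hexahydro-4H-inden-4-one carrying the 2β-O,1′-O-silylene (H-3a β; H-7a α; C5=C6), via β,γ-enone 15 (not isolated)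
Conditions: Dess–Martin periodinane, NaHCO3, CH2Cl2, rt; filter, concentrate; then NaOMe (0.3 equiv), MeOH, rt
Reagents that add atoms: none
Why: Oxidation gives the β,γ-unsaturated ketone, which methoxide conjugates through the dienolate; under these equilibrating conditions C7 (γ-protonation) and C3a (epimerisation next to the carbonyl) should settle in the arrangement with trans ring fusion and an equatorial isopropyl group trans to the C7a–C1 bond.

Step 11
Reactants: 16
Product: 17 5β,6β-dihydroxy-7α-isopropyl-octahydro-4H-inden-4-one carrying the 2β-O,1′-O-silylene (trans-fused)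
Conditions: OsO4 (2 mol%), N-methylmorpholine N-oxide, acetone/H2O, rt
Reagents that add atoms: osmium tetroxide O=[Os](=O)(=O)=O; N-methylmorpholine N-oxide C[N+]1([O-])CCOCC1
Why: Upjohn dihydroxylation; osmylation is syn and should occur on the β-face, anti to the adjacent α-isopropyl group, which gives the cis-diol with the C5–O bond axial and the C6–O bond equatorial.

Step 12
Reactants: 17
Product: 18 5β,6β-O-isopropylidene derivative of 17
Conditions: Me2C(OMe)2, PPTS (cat.), CH2Cl2, rt
Reagents that add atoms: 2,2-dimethoxypropane COC(C)(C)OC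
Why: Acetonide formation on the cis-diol protects the hydroxy ketone against retro-aldol cleavage and locks C5 in the cis arrangement for the basic step that follows.

Step 13
Reactants: 18
Product: 19 4-methylidene analogue of 18 (5β,6β-acetonide; 2β-O,1′-O-silylene)
Conditions: Ph3PCH3Br, KOtBu, THF, 0 °C; then 18, 0 to 45 °C
Reagents that add atoms: methyltriphenylphosphonium bromide C[P+](c1ccccc1)(c1ccccc1)c1ccccc1.[Br-]
Why: Wittig methylenation of the only ketone; C3a, the one enolisable stereocentre, is already in its stable trans arrangement, which the axial C5–O bond reinforces.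

Step 14
Reactants: 19
Product: 20 4-methylidene-5β,6β-diol (2β-O,1′-O-silylene retained)
Conditions: AcOH/H2O (4:1), 40 °C
Reagents that add atoms: none
Why: Acid hydrolysis of the dioxolane acetonide; the di-tert-butylsilylene of the 1,3-diol is stable to aqueous acetic acid.

Step 15
Reactants: 20; 21 (S)-2-methylbutanoic anhydride
Product: 23 6β-O-[(2S)-2-methylbutanoyl] 5β-alcohol, via stannylene acetal 22 (not isolated)
Conditions: Bu2SnO, toluene, reflux (Dean–Stark); then 21, rt
Reagents that add atoms: none
Why: Tin-mediated regioselective acylation; the dibutylstannylene acetal of a cis-diol is acylated at the equatorial oxygen (C6–O), and the amine-free conditions avoid racemisation of the acyl α-stereocentre.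

Step 16
Reactants: 23; 24 (E)-3-methylpent-2-enoic acid
Product: 26 5β-O-[(2E)-3-methylpent-2-enoyl] 6β-O-[(2S)-2-methylbutanoyl] diester (2β-O,1′-O-silylene), via mixed anhydride 25 (not isolated)
Conditions: 24, 2,4,6-Cl3C6H2COCl, Et3N, THF, rt; then 23, DMAP, toluene, rt
Reagents that add atoms: none
Why: Yamaguchi esterification of the remaining hindered axial allylic alcohol; the preformed mixed anhydride reacts under mild conditions that should not isomerise or deconjugate the trisubstituted enoate.

Step 17
Reactants: 26
Product: 27 diester 2β,1′-diol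
Conditions: HF·pyridine, pyridine/THF, 0 °C to rt
Reagents that add atoms: none
Why: Fluoride cleavage of the silylene; the two esters and the exocyclic alkene are inert to HF·pyridine.

Step 18
Reactants: 27
Product: 28 diester 2-ketone with free (1′R)-hydroxyl (β-hydroxy ketone)
Conditions: TEMPO (10 mol%), PhI(OAc)2, CH2Cl2, rt
Reagents that add atoms: none
Why: Oxoammonium oxidation is sensitive to steric hindrance; the ring carbinol at C2, flanked by a CH2 group, should be oxidised in preference to the side-chain carbinol, which sits next to the branched C1 in the pocket beside the C7 isopropyl group.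

Step 19
Reactants: 28
Product: 29 target
Conditions: Ac2O, pyridine, DMAP (cat.), CH2Cl2, 0 °C to rt
Reagents that add atoms: acetic anhydride CC(=O)OC(C)=O
Why: DMAP-catalysed acetylation of the β-hydroxy ketone under mild conditions gives the target without exposing the β-acetoxy ketone to strong base.

## Compound list

1 | isopropylmalonic acid | CC(C)C(C(=O)O)C(=O)O | starting material
2 | acetaldehyde | CC=O | starting material
3 | (E)-2-isopropylbut-2-enoic acid | C/C=C(\C(C)C)C(=O)O | intermediate
4 | cyclopenta-1,3-diene | C1=CCC=C1 | starting material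
5 | (E)-2-isopropylbut-2-enoyl chloride | C/C=C(\C(C)C)C(Cl)=O | intermediate
6 | isopropyl(vinyl)ketene | C=CC(=C=O)C(C)C | intermediate
7 | rac-(1R,5S,7S)-7-isopropyl-7-vinylbicyclo[3.2.0]hept-2-en-6-one (cis-fused, isopropyl endo; enantiomer carried on is drawn) | O=C1[C@H]2CC=C[C@H]2[C@@]1(C=C)C(C)C | intermediate
8 | rac-2-exo-bromo-3-endo-hydroxy-7-endo-isopropyl-7-exo-vinylbicyclo[3.2.0]heptan-6-one | O=C1[C@H]2C[C@@H](O)[C@H](Br)[C@H]2[C@@]1(C=C)C(C)C | intermediate
9 | rac-2-exo-bromo-7-endo-isopropyl-7-exo-vinylbicyclo[3.2.0]heptane-3,6-dione | O=C1[C@H]2CC(=O)[C@H](Br)[C@H]2[C@@]1(C=C)C(C)C | intermediate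
10 | rac-2-exo-(1-hydroxyethyl)-7-endo-isopropyl-7-exo-vinylbicyclo[3.2.0]heptane-3,6-dione, syn aldol | O=C1[C@H]2CC(=O)[C@H]([C@@H](C)O)[C@H]2[C@@]1(C=C)C(C)C | intermediate
11 | 2-exo-[(1R)-1-acetoxyethyl]-7-endo-isopropyl-7-exo-vinylbicyclo[3.2.0]heptane-3,6-dione | O=C1[C@H]2CC(=O)[C@H]([C@@H](C)OC(C)=O)[C@H]2[C@@]1(C=C)C(C)C | intermediate
12 | 2-exo-[(1R)-1-hydroxyethyl]-7-endo-isopropyl-7-exo-vinylbicyclo[3.2.0]heptane-3-endo,6-endo-diol | O[C@H]1[C@H]2C[C@@H](O)[C@H]([C@@H](C)O)[C@H]2[C@@]1(C=C)C(C)C | intermediate
13 | 3-O,1′-O-(di-tert-butylsilylene) derivative of 12 | O[C@H]1[C@H]2C[C@H]3O[Si](C(C)(C)C)(C(C)(C)C)O[C@H](C)[C@@H]3[C@H]2[C@@]1(C=C)C(C)C | intermediate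
14 | cis-fused hexahydroinden-4-ol (C6=C7, 7-isopropyl, 2β-O,1′-O-silylene, side chain 1α, C4 epimers) | OC1CC=C(C(C)C)[C@H]2[C@@H]1C[C@H]3O[Si](C(C)(C)C)(C(C)(C)C)O[C@H](C)[C@H]23 | intermediate
15 | cis-fused β,γ-unsaturated 4-ketone corresponding to 14 | O=C1CC=C(C(C)C)[C@H]2[C@@H]1C[C@H]3O[Si](C(C)(C)C)(C(C)(C)C)O[C@H](C)[C@H]23 | intermediate
16 | trans-fused conjugated enone (C5=C6, 7α-isopropyl, H-3a β, H-7a α, silylene) | O=C1C=C[C@@H](C(C)C)[C@H]2[C@H]1C[C@H]3O[Si](C(C)(C)C)(C(C)(C)C)O[C@H](C)[C@H]23 | intermediate
17 | 5β,6β-dihydroxy ketone (silylene) | O=C1[C@H](O)[C@H](O)[C@@H](C(C)C)[C@H]2[C@H]1C[C@H]3O[Si](C(C)(C)C)(C(C)(C)C)O[C@H](C)[C@H]23 | intermediate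
18 | 5β,6β-O-isopropylidene ketone (silylene) | O=C1[C@@H]4OC(C)(C)O[C@@H]4[C@@H](C(C)C)[C@H]2[C@H]1C[C@H]3O[Si](C(C)(C)C)(C(C)(C)C)O[C@H](C)[C@H]23 | intermediate
19 | 4-methylidene 5β,6β-acetonide (silylene) | C=C1[C@@H]4OC(C)(C)O[C@@H]4[C@@H](C(C)C)[C@H]2[C@H]1C[C@H]3O[Si](C(C)(C)C)(C(C)(C)C)O[C@H](C)[C@H]23 | intermediate
20 | 4-methylidene-5β,6β-diol (silylene) | C=C1[C@H](O)[C@H](O)[C@@H](C(C)C)[C@H]2[C@H]1C[C@H]3O[Si](C(C)(C)C)(C(C)(C)C)O[C@H](C)[C@H]23 | intermediate
21 | (S)-2-methylbutanoic anhydride | CC[C@H](C)C(=O)OC(=O)[C@@H](C)CC | starting material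
22 | 5,6-O-dibutylstannylene acetal of 20 | C=C1[C@@H]4O[Sn](CCCC)(CCCC)O[C@@H]4[C@@H](C(C)C)[C@H]2[C@H]1C[C@H]3O[Si](C(C)(C)C)(C(C)(C)C)O[C@H](C)[C@H]23 | intermediate
23 | 6β-O-[(2S)-2-methylbutanoyl] 5β-alcohol (silylene) | C=C1[C@H](O)[C@H](OC(=O)[C@@H](C)CC)[C@@H](C(C)C)[C@H]2[C@H]1C[C@H]3O[Si](C(C)(C)C)(C(C)(C)C)O[C@H](C)[C@H]23 | intermediate
24 | (E)-3-methylpent-2-enoic acid | CC/C(C)=C/C(=O)O | starting material
25 | (2E)-3-methylpent-2-enoic 2,4,6-trichlorobenzoic anhydride | CC/C(C)=C/C(=O)OC(=O)c1c(Cl)cc(Cl)cc1Cl | intermediate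
26 | 5β,6β-diester (silylene) | C=C1[C@H](OC(=O)/C=C(\C)CC)[C@H](OC(=O)[C@@H](C)CC)[C@@H](C(C)C)[C@H]2[C@H]1C[C@H]3O[Si](C(C)(C)C)(C(C)(C)C)O[C@H](C)[C@H]23 | intermediate
27 | diester 2β,1′-diol | C=C1[C@H](OC(=O)/C=C(\C)CC)[C@H](OC(=O)[C@@H](C)CC)[C@@H](C(C)C)[C@H]2[C@H]1C[C@@H](O)[C@@H]2[C@@H](C)O | intermediate
28 | diester 2-ketone with free (1′R)-hydroxyl | C=C1[C@H](OC(=O)/C=C(\C)CC)[C@H](OC(=O)[C@@H](C)CC)[C@@H](C(C)C)[C@H]2[C@H]1CC(=O)[C@@H]2[C@@H](C)O | intermediate
29 | target, (1S,3aR,5S,6R,7S,7aR)-1-[(1R)-1-acetoxyethyl]-7-isopropyl-4-methylidene-2-oxo-octahydro-1H-indene-5,6-diyl 5-[(2E)-3-methylpent-2-enoate] 6-[(2S)-2-methylbutanoate] | C=C1[C@@H]2CC(=O)[C@H]([C@@H](C)OC(C)=O)[C@H]2[C@H](C(C)C)[C@@H](OC(=O)[C@@H](C)CC)[C@H]1OC(=O)/C=C(\C)CC | target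

## Step count

Total step count: 19. Longest linear sequence: 19 steps (1 to 29); 21 and 24 are purchased.

## Steps most likely to fail

**Step 10.** The base-mediated conjugation may discriminate incompletely between the two C7 epimers and between the ring-fusion isomers, because both centres are set only by thermodynamics. The fallback sets out from 15, which is then isolated. LiBH(s-Bu)3 should reduce the ketone from the convex α-face to the 4β-alcohol F2. Hydroxyl-directed hydrogenation with [Ir(cod)(PCy3)(py)]PF6 should deliver hydrogen to the β-face of the C6=C7 alkene and give the saturated alcohol F3 with the isopropyl group α. Dess–Martin oxidation gives the cis-fused saturated ketone F4, which NaOMe in MeOH equilibrates at C3a to the trans-fused ketone F5. Kinetic enolisation towards the CH2 group (LDA, TMSCl) gives the trimethylsilyl enol ether F6, and Saegusa–Ito oxidation with Pd(OAc)2 returns to the route at 16. If only the ring fusion is incomplete, ketone 18 can be re-equilibrated with base, since its axial C5–O bond disfavours the cis isomer.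

**Step 5.** The carbon–carbon bond formation may show poor syn/anti selectivity, and the aldol may suffer retro-aldol cleavage or dehydration. The fallback sets out from 9. Reductive silylation (Zn, TMSCl, THF) gives the regiodefined silyl enol ether F1. This is converted in one pot (MeLi, then Cp2ZrCl2, then acetaldehyde at −78 °C) through the zirconium enolate, whose aldol additions are syn-selective whatever the enolate geometry, and the sequence returns to the route at 10.

**Step 18.** The oxidant may discriminate poorly between the two secondary hydroxyls, or over-oxidise to the β-diketone. The fallback sets out from 27 and reverses the order of events. The lipase of step 6 with vinyl acetate should acetylate the (R)-configured methyl carbinol and give the monoacetate F7. Dess–Martin oxidation of the remaining ring carbinol then gives 29 directly.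

## Further compounds

F1 | step 5 | rac-7-endo-isopropyl-3-(trimethylsilyloxy)-7-exo-vinylbicyclo[3.2.0]hept-2-en-6-one | O=C1[C@H]2CC(O[Si](C)(C)C)=C[C@H]2[C@@]1(C=C)C(C)C
F2 | step 10 | cis-fused 4β-alcohol from 15 (C6=C7, silylene) | O[C@@H]1CC=C(C(C)C)[C@H]2[C@@H]1C[C@H]3O[Si](C(C)(C)C)(C(C)(C)C)O[C@H](C)[C@H]23
F3 | step 10 | cis-fused saturated 4β-alcohol with 7α-isopropyl (silylene) | O[C@@H]1CC[C@@H](C(C)C)[C@H]2[C@@H]1C[C@H]3O[Si](C(C)(C)C)(C(C)(C)C)O[C@H](C)[C@H]23
F4 | step 10 | cis-fused saturated 4-ketone with 7α-isopropyl (silylene) | O=C1CC[C@@H](C(C)C)[C@H]2[C@@H]1C[C@H]3O[Si](C(C)(C)C)(C(C)(C)C)O[C@H](C)[C@H]23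
F5 | step 10 | trans-fused saturated 4-ketone with 7α-isopropyl (silylene) | O=C1CC[C@@H](C(C)C)[C@H]2[C@H]1C[C@H]3O[Si](C(C)(C)C)(C(C)(C)C)O[C@H](C)[C@H]23
F6 | step 10 | trimethylsilyl enol ether of F5 (C4=C5) | C[Si](C)(C)OC1=CC[C@@H](C(C)C)[C@H]2[C@H]1C[C@H]3O[Si](C(C)(C)C)(C(C)(C)C)O[C@H](C)[C@H]23
F7 | step 18 | diester 2β-alcohol (1′R)-acetate | C=C1[C@H](OC(=O)/C=C(\C)CC)[C@H](OC(=O)[C@@H](C)CC)[C@@H](C(C)C)[C@H]2[C@H]1C[C@@H](O)[C@@H]2[C@@H](C)OC(C)=O
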